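**Retrosynthetic overview**
1. Target 31 ⇐ DIBAL-H opening of the bridged Z-enoate ε-lactone 30 (latent CH2OH + Z-enal) ⇐ B-alkyl Suzuki coupling of vinyl lactone 17 with bromotrienol 28.
2. 28 ⇐ Negishi coupling (homoprenylzinc) ⇐ hydrozirconation/iodination ⇐ enantioselective 2-butynylation of (E)-3-bromo-2-methylacrolein 20.
3. 17 ⇐ intramolecular HWE lactonisation onto the C–Si-derived ketone ⇐ MeMgBr addition to the 2-hydroxymethyl-2-vinylcyclohexanone 10.
4. 10 ⇐ hydroxyl-directed epoxidation/semipinacol ring expansion of dienyl cyclopentanol 8 ⇐ chloroprene Grignard + silyl ketone 5 ⇐ cyclopentenone (asymmetric conjugate silylation/allylation).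
5. Ring order: cyclopentane (purchased) → cyclohexane (ring expansion, step 3) → temporary lactone ring (step 7), opened in step 14.

Assumption: hydroxyl groups in the organoboron and organozirconium intermediates 16, 24 and 29 are drawn free, because O–B and O–Zr bonds formed with excess reagent are hydrolysed on work-up.

**Step 1**
Reactants: 1 cyclopent-2-en-1-one; 2 3-iodoprop-1-ene
Product: 5 (2S,3S)-3-[dimethyl(phenyl)silyl]-2-(prop-2-en-1-yl)cyclopentan-1-one, via boron enolate 3 (not isolated), via lithium enolate 4 (not isolated)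
Conditions: PhMe2Si–Bpin, CuCl (2 mol %), chiral imidazolinium NHC precursor (2.2 mol %), NaOt-Bu (5 mol %), THF, −78 °C; then MeLi, −78 °C; 2, DMPU, −78 → −30 °C
Reagents that add atoms: (dimethylphenylsilyl)boronic acid pinacol ester C[Si](C)(c1ccccc1)B1OC(C)(C)C(C)(C)O1
Why: Cu–NHC-catalysed enantioselective conjugate silyl addition sets the silyl-bearing carbon by ligand control, and the regiodefined enolate (released as its lithium enolate) is C-allylated anti to the bulky silyl group (three-component conjugate addition–enolate alkylation), giving the 2,3-trans ketone.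

**Step 2**
Reactants: 5 (2S,3S)-3-[dimethyl(phenyl)silyl]-2-(prop-2-en-1-yl)cyclopentan-1-one; 6 2-chlorobuta-1,3-diene
Product: 8 (1S,2S,3S)-1-(buta-1,3-dien-2-yl)-3-[dimethyl(phenyl)silyl]-2-(prop-2-en-1-yl)cyclopentan-1-ol, via dienyl Grignard reagent 7 (not isolated)
Conditions: 6, Mg, THF, 50 °C; anhydrous CeCl3, THF, −78 °C, then 5; aq NH4Cl
Reagents that add atoms: none
Why: Grignard (organocerium) 1,2-addition occurs anti to the α-allyl group, as usual for 2-substituted cyclopentanones, so the tertiary hydroxyl ends cis to allyl while CeCl3 suppresses enolisation.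

**Step 3**
Reactants: 8 (1S,2S,3S)-1-(buta-1,3-dien-2-yl)-3-[dimethyl(phenyl)silyl]-2-(prop-2-en-1-yl)cyclopentan-1-ol
Product: 10 (2S,3S,4S)-4-[dimethyl(phenyl)silyl]-2-ethenyl-2-(hydroxymethyl)-3-(prop-2-en-1-yl)cyclohexan-1-one, via vinyl epoxide 9 (not isolated)
Conditions: VO(acac)2 (5 mol %), t-BuOOH (1.2 equiv), CH2Cl2, 0 °C; then ZnBr2 (1.1 equiv), −20 → 0 °C
Reagents that add atoms: tert-butyl hydroperoxide CC(C)(C)OO
Why: Hydroxyl-directed vanadium epoxidation of the proximal diene double bond (the vinyl arm turns toward the unsubstituted ring CH2 to avoid the allyl-bearing carbon, which fixes the epoxide face) is followed by a zinc-chelated semipinacol ring expansion of the α-hydroxy epoxide, in which the more substituted, β-silyl-activated ring carbon migrates anti to the breaking allylic C–O bond with retention, setting the quaternary carbon with CH2OH cis to allyl.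

**Step 4**
Reactants: 10 (2S,3S,4S)-4-[dimethyl(phenyl)silyl]-2-ethenyl-2-(hydroxymethyl)-3-(prop-2-en-1-yl)cyclohexan-1-one
Product: 11 (1S,2S,3S,4S)-4-[dimethyl(phenyl)silyl]-2-ethenyl-2-(hydroxymethyl)-1-methyl-3-(prop-2-en-1-yl)cyclohexan-1-ol
Conditions: MeMgBr (3.5 equiv), THF, −78 → −20 °C; aq NH4Cl
Reagents that add atoms: methylmagnesium bromide C[Mg]Br
Why: Grignard addition to the α-quaternary cyclohexanone proceeds by axial attack on the face opposite the axial CH2O–Mg arm and the allyl group (chelation and 1,3-diaxial control agree), placing methyl cis to vinyl and the new hydroxyl cis to CH2OH.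

**Step 5**
Reactants: 11 (1S,2S,3S,4S)-4-[dimethyl(phenyl)silyl]-2-ethenyl-2-(hydroxymethyl)-1-methyl-3-(prop-2-en-1-yl)cyclohexan-1-ol
Product: 12 (1S,2S,3S,4S)-2-ethenyl-2-(hydroxymethyl)-1-methyl-3-(prop-2-en-1-yl)cyclohexane-1,4-diol
Conditions: KH, t-BuOOH, NMP, 0 °C → rt; then TBAF, 70 °C
Reagents that add atoms: tert-butyl hydroperoxide CC(C)(C)OO
Why: Tamao–Fleming oxidation in its basic hydroperoxide/fluoride variant converts the hindered C–SiMe2Ph bond into C–OH with retention and leaves both terminal alkenes untouched.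

**Step 6**
Reactants: 12 (1S,2S,3S,4S)-2-ethenyl-2-(hydroxymethyl)-1-methyl-3-(prop-2-en-1-yl)cyclohexane-1,4-diol
Product: 13 [(1S,2S,5S,6S)-1-ethenyl-2,5-dihydroxy-2-methyl-6-(prop-2-en-1-yl)cyclohexyl]methyl 2-(diethoxyphosphoryl)propanoate
Conditions: 2-(diethoxyphosphoryl)propanoic acid (1.1 equiv), EDC·HCl, DMAP (10 mol %), CH2Cl2, −10 °C
Reagents that add atoms: 2-(diethoxyphosphoryl)propanoic acid CCOP(=O)(OCC)C(C)C(=O)O
Why: Steglich esterification acylates the only primary hydroxyl faster than the flanked secondary and the tertiary hydroxyls; no ring stereocentre is touched and the phosphonate α-carbon is an inconsequential epimer mixture.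

**Step 7**
Reactants: 13 [(1S,2S,5S,6S)-1-ethenyl-2,5-dihydroxy-2-methyl-6-(prop-2-en-1-yl)cyclohexyl]methyl 2-(diethoxyphosphoryl)propanoate
Product: 15 (1S,5Z,9S,10R)-1-ethenyl-9-hydroxy-5,9-dimethyl-10-(prop-2-en-1-yl)-3-oxabicyclo[4.3.1]dec-5-en-4-one, via keto phosphonate 14 (not isolated)
Conditions: TPAP (5 mol %), NMO, 4 Å MS, CH2Cl2, rt; then dilution with MeCN (0.005 M), LiCl, DBU, rt → 45 °C
Reagents that add atoms: none
Why: Ley–Griffith oxidation of the secondary alcohol and in-flask intramolecular Horner–Wadsworth–Emmons olefination (Masamune–Roush conditions) close the seven-membered lactone, whose ring forces the carbonyl cis to the allyl-bearing carbon and so fixes the tetrasubstituted alkene as Z.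

**Step 8**
Reactants: 15 (1S,5Z,9S,10R)-1-ethenyl-9-hydroxy-5,9-dimethyl-10-(prop-2-en-1-yl)-3-oxabicyclo[4.3.1]dec-5-en-4-one
Product: 17 (1S,5Z,9S,10R)-1-ethenyl-9-hydroxy-10-(3-hydroxypropyl)-5,9-dimethyl-3-oxabicyclo[4.3.1]dec-5-en-4-one, via alkylborane 16 (not isolated)
Conditions: 9-BBN (1.3 equiv), THF, 0 °C → rt; then H2O2, aq NaHCO3, 0 °C
Reagents that add atoms: hydrogen peroxide OO
Why: Brown hydroboration–oxidation with 9-BBN is anti-Markovnikov and selects the unhindered allyl group over the neopentyl-type vinyl group on the quaternary carbon and over the tetrasubstituted enoate.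

**Step 9**
Reactants: 18 2-methylprop-2-enal
Product: 20 (2E)-3-bromo-2-methylprop-2-enal, via dibromo aldehyde 19 (not isolated)
Conditions: Br2, CH2Cl2, −78 → 0 °C; then Et3N, 0 °C → rt
Reagents that add atoms: bromine BrBr
Why: Alkene bromination followed by base-induced dehydrobromination can only give the β-bromo enal (the α-carbon has no hydrogen) and delivers the thermodynamically favoured E isomer.

**Step 10**
Reactants: 20 (2E)-3-bromo-2-methylprop-2-enal; 21 1-bromobut-2-yne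
Product: 23 (1E,3R)-1-bromo-2-methylhept-1-en-5-yn-3-ol, via allenylboronate 22 (not isolated)
Conditions: 21, B2pin2, CuCl/Xantphos (5 mol %), KOt-Bu, THF, 0 °C; filtration (Celite), switch to toluene; 20, (R)-TRIP (5 mol %), 4 Å MS, −30 °C; aqueous work-up
Reagents that add atoms: none
Why: Proposed new method: a telescoped copper-catalysed SN2′ borylation of the propargylic bromide to the 1-methylallenyl boronate 22, followed by chiral-phosphoric-acid-catalysed allenylboration of enal 20, in which the acid binds a pinacol oxygen and the formyl C–H in a chair-like six-membered SE2′ transition state so that the allene CH2 terminus adds to the Re face of the aldehyde, setting the (R)-carbinol and giving only the homopropargylic (internal alkyne) alcohol; the closest known reactions are phosphoric-acid-catalysed propargylation of aldehydes with the unsubstituted allenylboronate and copper-catalysed borylation of propargylic electrophiles, neither shown for an allenylboronate substituted at the boron-bearing carbon nor run in one flask.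

**Step 11**
Reactants: 23 (1E,3R)-1-bromo-2-methylhept-1-en-5-yn-3-ol
Product: 25 (1E,3R,5E)-1-bromo-6-iodo-2-methylhepta-1,5-dien-3-ol, via alkenylzirconocene 24 (not isolated)
Conditions: Cp2Zr(H)Cl (2.5 equiv), THF, rt → 40 °C; then I2, 0 °C
Reagents that add atoms: iodine II
Why: Schwartz hydrozirconation adds Zr–H syn, with zirconium settling on the less hindered methyl-bearing alkyne carbon under equilibrating conditions (about 9:1 or better), and iodinolysis with retention gives the E-vinyl iodide while the vinyl bromide is untouched.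

**Step 12**
Reactants: 25 (1E,3R,5E)-1-bromo-6-iodo-2-methylhepta-1,5-dien-3-ol; 26 5-bromo-2-methylpent-2-ene
Product: 28 (1E,3R,5E)-1-bromo-2,6,10-trimethylundeca-1,5,9-trien-3-ol, via homoprenylzinc bromide 27 (not isolated)
Conditions: 26, Zn dust, LiCl, THF, 50 °C; then 25, Pd(PPh3)4 (5 mol %), THF, rt
Reagents that add atoms: none
Why: Negishi coupling of the alkylzinc reagent at the vinyl iodide (far more reactive than the vinyl bromide) proceeds with retention of alkene geometry and completes the E-trisubstituted alkene.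

**Step 13**
Reactants: 17 (1S,5Z,9S,10R)-1-ethenyl-9-hydroxy-10-(3-hydroxypropyl)-5,9-dimethyl-3-oxabicyclo[4.3.1]dec-5-en-4-one; 28 (1E,3R,5E)-1-bromo-2,6,10-trimethylundeca-1,5,9-trien-3-ol
Product: 30 (1S,5Z,9S,10R)-9-hydroxy-1-[(3E,5R,7E)-5-hydroxy-4,8,12-trimethyltrideca-3,7,11-trien-1-yl]-10-(3-hydroxypropyl)-5,9-dimethyl-3-oxabicyclo[4.3.1]dec-5-en-4-one, via alkylborane 29 (not isolated)
Conditions: 17, 9-BBN (4 equiv), THF, 60 °C; then aq K3PO4, 28, PdCl2(dppf) (10 mol %), AsPh3, DMF, rt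
Reagents that add atoms: none
Why: 9-BBN hydroboration of the hindered vinyl group followed by Suzuki–Miyaura B-alkyl coupling with the alkenyl bromide joins the side chain with retention of the E geometry and tolerates the free hydroxyls and the lactone.

**Step 14**
Reactants: 30 (1S,5Z,9S,10R)-9-hydroxy-1-[(3E,5R,7E)-5-hydroxy-4,8,12-trimethyltrideca-3,7,11-trien-1-yl]-10-(3-hydroxypropyl)-5,9-dimethyl-3-oxabicyclo[4.3.1]dec-5-en-4-one
Product: 31 (2Z)-2-[(2R,3S,4S)-4-hydroxy-3-(hydroxymethyl)-3-[(3E,5R,7E)-5-hydroxy-4,8,12-trimethyltrideca-3,7,11-trien-1-yl]-2-(3-hydroxypropyl)-4-methylcyclohexylidene]propanal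
Conditions: DIBAL-H (5 equiv), CH2Cl2, −78 °C; Rochelle salt
Reagents that add atoms: none
Why: DIBAL-H half-reduction of the lactone gives an aluminium hemiacetal that collapses on work-up to the primary alcohol and the conjugated aldehyde, whose Z geometry was locked in the ring.

**Compound list**
1 | cyclopent-2-en-1-one | O=C1C=CCC1 | starting material
2 | 3-iodoprop-1-ene (allyl iodide) | C=CCI | starting material
3 | 2-{[(3S)-3-[dimethyl(phenyl)silyl]cyclopent-1-en-1-yl]oxy}-4,4,5,5-tetramethyl-1,3,2-dioxaborolane (boron enolate) | CC1(C)OB(OC2=C[C@@H]([Si](C)(C)c3ccccc3)CC2)OC1(C)C | intermediate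
4 | lithium (3S)-3-[dimethyl(phenyl)silyl]cyclopent-1-en-1-olate (lithium enolate) | [Li]OC1=C[C@@H]([Si](C)(C)c2ccccc2)CC1 | intermediate
5 | (2S,3S)-3-[dimethyl(phenyl)silyl]-2-(prop-2-en-1-yl)cyclopentan-1-one | O=C1[C@H](CC=C)[C@@H]([Si](C)(C)c2ccccc2)CC1 | intermediate
6 | 2-chlorobuta-1,3-diene (chloroprene) | C=CC(Cl)=C | starting material
7 | (buta-1,3-dien-2-yl)magnesium chloride | C=CC(=C)[Mg]Cl | intermediate
8 | (1S,2S,3S)-1-(buta-1,3-dien-2-yl)-3-[dimethyl(phenyl)silyl]-2-(prop-2-en-1-yl)cyclopentan-1-ol | C=CC(=C)[C@@]1(O)[C@H](CC=C)[C@@H]([Si](C)(C)c2ccccc2)CC1 | intermediate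
9 | (1S,2S,3S)-3-[dimethyl(phenyl)silyl]-1-[(2R)-2-ethenyloxiran-2-yl]-2-(prop-2-en-1-yl)cyclopentan-1-ol | C=C[C@@]1(CO1)[C@@]2(O)[C@H](CC=C)[C@@H]([Si](C)(C)c3ccccc3)CC2 | intermediate
10 | (2S,3S,4S)-4-[dimethyl(phenyl)silyl]-2-ethenyl-2-(hydroxymethyl)-3-(prop-2-en-1-yl)cyclohexan-1-one | C=C[C@@]1(CO)[C@H](CC=C)[C@@H]([Si](C)(C)c2ccccc2)CCC1=O | intermediate
11 | (1S,2S,3S,4S)-4-[dimethyl(phenyl)silyl]-2-ethenyl-2-(hydroxymethyl)-1-methyl-3-(prop-2-en-1-yl)cyclohexan-1-ol | C=C[C@@]1(CO)[C@H](CC=C)[C@@H]([Si](C)(C)c2ccccc2)CC[C@]1(C)O | intermediate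
12 | (1S,2S,3S,4S)-2-ethenyl-2-(hydroxymethyl)-1-methyl-3-(prop-2-en-1-yl)cyclohexane-1,4-diol | C=C[C@@]1(CO)[C@H](CC=C)[C@@H](O)CC[C@]1(C)O | intermediate
13 | [(1S,2S,5S,6S)-1-ethenyl-2,5-dihydroxy-2-methyl-6-(prop-2-en-1-yl)cyclohexyl]methyl 2-(diethoxyphosphoryl)propanoate (epimers at the phosphonate carbon) | C=C[C@@]1(COC(=O)C(C)P(=O)(OCC)OCC)[C@H](CC=C)[C@@H](O)CC[C@]1(C)O | intermediate
14 | [(1S,2S,6S)-1-ethenyl-2-hydroxy-2-methyl-5-oxo-6-(prop-2-en-1-yl)cyclohexyl]methyl 2-(diethoxyphosphoryl)propanoate | C=C[C@@]1(COC(=O)C(C)P(=O)(OCC)OCC)[C@H](CC=C)C(=O)CC[C@]1(C)O | intermediate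
15 | (1S,5Z,9S,10R)-1-ethenyl-9-hydroxy-5,9-dimethyl-10-(prop-2-en-1-yl)-3-oxabicyclo[4.3.1]dec-5-en-4-one | C=C[C@]12COC(=O)/C(C)=C(/CC[C@]1(C)O)[C@H]2CC=C | intermediate
16 | (1S,5Z,9S,10R)-10-[3-(9-borabicyclo[3.3.1]nonan-9-yl)propyl]-1-ethenyl-9-hydroxy-5,9-dimethyl-3-oxabicyclo[4.3.1]dec-5-en-4-one | C=C[C@]12COC(=O)/C(C)=C(/CC[C@]1(C)O)[C@H]2CCCB3C4CCCC3CCC4 | intermediate
17 | (1S,5Z,9S,10R)-1-ethenyl-9-hydroxy-10-(3-hydroxypropyl)-5,9-dimethyl-3-oxabicyclo[4.3.1]dec-5-en-4-one | C=C[C@]12COC(=O)/C(C)=C(/CC[C@]1(C)O)[C@H]2CCCO | intermediate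
18 | 2-methylprop-2-enal (methacrolein) | C=C(C)C=O | starting material
19 | 2,3-dibromo-2-methylpropanal (racemic) | O=CC(C)(Br)CBr | intermediate
20 | (2E)-3-bromo-2-methylprop-2-enal | O=C/C(C)=C/Br | intermediate
21 | 1-bromobut-2-yne | CC#CCBr | starting material
22 | 2-(buta-2,3-dien-2-yl)-4,4,5,5-tetramethyl-1,3,2-dioxaborolane | C=C=C(C)B1OC(C)(C)C(C)(C)O1 | intermediate
23 | (1E,3R)-1-bromo-2-methylhept-1-en-5-yn-3-ol | CC#CC[C@@H](O)/C(C)=C/Br | intermediate
24 | [(2E,5R,6E)-7-bromo-5-hydroxy-6-methylhepta-2,6-dien-2-yl]chlorobis(cyclopentadienyl)zirconium | C/C(=C\C[C@@H](O)/C(C)=C/Br)[Zr](Cl)(C1C=CC=C1)C1C=CC=C1 | intermediate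
25 | (1E,3R,5E)-1-bromo-6-iodo-2-methylhepta-1,5-dien-3-ol | C/C(I)=C\C[C@@H](O)/C(C)=C/Br | intermediate
26 | 5-bromo-2-methylpent-2-ene | CC(C)=CCCBr | starting material
27 | (4-methylpent-3-en-1-yl)zinc bromide | CC(C)=CCC[Zn]Br | intermediate
28 | (1E,3R,5E)-1-bromo-2,6,10-trimethylundeca-1,5,9-trien-3-ol | CC(C)=CCC/C(C)=C/C[C@@H](O)/C(C)=C/Br | intermediate
29 | (1S,5Z,9S,10R)-1-[2-(9-borabicyclo[3.3.1]nonan-9-yl)ethyl]-9-hydroxy-10-(3-hydroxypropyl)-5,9-dimethyl-3-oxabicyclo[4.3.1]dec-5-en-4-one | C(C[C@]12COC(=O)/C(C)=C(/CC[C@]1(C)O)[C@H]2CCCO)B3C4CCCC3CCC4 | intermediate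
30 | (1S,5Z,9S,10R)-9-hydroxy-1-[(3E,5R,7E)-5-hydroxy-4,8,12-trimethyltrideca-3,7,11-trien-1-yl]-10-(3-hydroxypropyl)-5,9-dimethyl-3-oxabicyclo[4.3.1]dec-5-en-4-one | CC(C)=CCC/C(C)=C/C[C@@H](O)/C(C)=C/CC[C@]12COC(=O)/C(C)=C(/CC[C@]1(C)O)[C@H]2CCCO | intermediate
31 | (2Z)-2-[(2R,3S,4S)-4-hydroxy-3-(hydroxymethyl)-3-[(3E,5R,7E)-5-hydroxy-4,8,12-trimethyltrideca-3,7,11-trien-1-yl]-2-(3-hydroxypropyl)-4-methylcyclohexylidene]propanal (CNP0330845.1) | CC(C)=CCC/C(C)=C/C[C@@H](O)/C(C)=C/CC[C@@]1(CO)[C@H](CCCO)/C(=C(/C)C=O)CC[C@]1(C)O | target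

**Totals**
Total step count: 14. Longest linear sequence: 10 (steps 1–8, 13, 14).

**Steps most likely to fail**

Step 3 (epoxidation/ring expansion). The risks are attack on the wrong epoxide face, migration of the unsubstituted ring CH2 instead of the allyl-bearing carbon, and side reactions of the ionised allylic epoxide. The fallback sets out from 8 and comes back at 10. Vinyl epoxide 9 is made under reagent control with a hafnium(IV)–bis(hydroxamic acid) catalyst and cumene hydroperoxide and is isolated. It is silylated (TMS-imidazole) to {[(1S,2S,3S)-3-[dimethyl(phenyl)silyl]-1-[(2R)-2-ethenyloxiran-2-yl]-2-(prop-2-en-1-yl)cyclopentyl]oxy}trimethylsilane F1. F1 is rearranged by the Suzuki–Tsuchihashi protocol (TiCl4, CH2Cl2, −78 °C), a concerted anti 1,2-shift of the epoxy silyl ether that avoids a free allyl cation. Aqueous work-up removes the silyl group and gives 10.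

Step 7 (seven-membered HWE ring closure onto a hindered ketone). The fallback sets out from 12 and comes back at 15. Selective acylation of the primary alcohol with 2-bromopropanoyl bromide (pyridine, −40 °C) gives [(1S,2S,5S,6S)-1-ethenyl-2,5-dihydroxy-2-methyl-6-(prop-2-en-1-yl)cyclohexyl]methyl 2-bromopropanoate F2. Dess–Martin oxidation gives [(1S,2S,6S)-1-ethenyl-2-hydroxy-2-methyl-5-oxo-6-(prop-2-en-1-yl)cyclohexyl]methyl 2-bromopropanoate F3. A SmI2-mediated intramolecular Reformatsky aldol (THF, −78 °C, high dilution) closes the ring to (1S,9S,10S)-1-ethenyl-6,9-dihydroxy-5,9-dimethyl-10-(prop-2-en-1-yl)-3-oxabicyclo[4.3.1]decan-4-one F4. Trifluoroacetylation and DBU (E1cB dehydration into conjugation) give 15.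

Step 10 (proposed new butynylation). The fallback uses known chemistry, sets out from 20 and comes back at 23. Boronate 22 is made by the known copper-catalysed propargylic borylation of 21 and isolated by distillation. Uncatalysed thermal allenylboration of 20 gives racemic (1E)-1-bromo-2-methylhept-1-en-5-yn-3-ol F5. MnO2 oxidation gives (1E)-1-bromo-2-methylhept-1-en-5-yn-3-one F6. Corey–Bakshi–Shibata reduction ((S)-Me-CBS, catecholborane, toluene, −78 °C) gives 23.

**Further compounds**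
F1 | step 3 | {[(1S,2S,3S)-3-[dimethyl(phenyl)silyl]-1-[(2R)-2-ethenyloxiran-2-yl]-2-(prop-2-en-1-yl)cyclopentyl]oxy}trimethylsilane | C=C[C@@]1(CO1)[C@@]2(O[Si](C)(C)C)[C@H](CC=C)[C@@H]([Si](C)(C)c3ccccc3)CC2
F2 | step 7 | [(1S,2S,5S,6S)-1-ethenyl-2,5-dihydroxy-2-methyl-6-(prop-2-en-1-yl)cyclohexyl]methyl 2-bromopropanoate | C=C[C@@]1(COC(=O)C(C)Br)[C@H](CC=C)[C@@H](O)CC[C@]1(C)O
F3 | step 7 | [(1S,2S,6S)-1-ethenyl-2-hydroxy-2-methyl-5-oxo-6-(prop-2-en-1-yl)cyclohexyl]methyl 2-bromopropanoate | C=C[C@@]1(COC(=O)C(C)Br)[C@H](CC=C)C(=O)CC[C@]1(C)O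
F4 | step 7 | (1S,9S,10S)-1-ethenyl-6,9-dihydroxy-5,9-dimethyl-10-(prop-2-en-1-yl)-3-oxabicyclo[4.3.1]decan-4-one (mixture at C5 and C6) | C=C[C@]12COC(=O)C(C)C(O)(CC[C@]1(C)O)[C@H]2CC=C
F5 | step 10 | (1E)-1-bromo-2-methylhept-1-en-5-yn-3-ol (racemic) | CC#CCC(O)/C(C)=C/Br
F6 | step 10 | (1E)-1-bromo-2-methylhept-1-en-5-yn-3-one | CC#CCC(=O)/C(C)=C/Br
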